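Remark: locants are those of the ent-kaurane skeleton (C1–C20, defined in the analysis), α is the face of the C10 methyl group, and the spectator ester at C15 is taken as tert-butyl so that it outlasts the hydride reduction of the lactone.

## Analysis of the target

The target 31 is a rearranged ent-kaurane with four rings. Rings A and B form a trans-fused decalin (C10 methyl α, H5 β) in which ring B carries the tetrasubstituted C8=C9 alkene. A bicyclo[3.2.1]octene is fused onto that alkene: the six-membered ring C (C8–C9–C11–C12–C13–C14) and the five-membered ring D (C11–C15–C16–C13–C12). There are seven stereocentres. In the AB part, the C1 acetate is equatorial and cis to the C10 methyl, and the C6 acetate is axial, syn to the C10 methyl and to the axial C4 methyl. In the bridged part (C11, C12, C13) the one-carbon bridge C12 lies on the α face and its hydroxyl points towards the C15–C16 bridge, which lies on the β face. The sensitive groups are the exo-methylene ketone (C15=O, C16=C17), the β-hydroxy ketone through bridgehead C11 (retro-aldol under base), the β,γ-unsaturated ketone C15=O/C8=C9 (light-sensitive) and two acetates that rule out strongly basic late steps. The synthesis is hard because quaternary C10 sits directly on a tetrasubstituted alkene with different carbon arms at both ends, and because the flat alkene separates the bridged stereocentres from those of the AB part. The strategy rests on one feature: C10 is bonded both to C9 of the alkene and to oxygenated C1, and C9 carries C11 in any case. An ester C1–O–C11 is therefore a three-atom tether that can deliver a C8≡C9 alkyne to a C10=C5–C6=C7 diene, forming ring B, C10 and the tetrasubstituted alkene in one step. The tether sets C10 only in the sense with oxygen β at C1, so C1 has to be inverted afterwards.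

## Retrosynthetic reasoning

**C16=C17 and the free hydroxyl.** The enone is the most reactive group, so it is made last but one: 31 comes from its silyl ether 30, and 30 from ketone 28 by α-methylenation. The cut is safe because C16 is the only enolisable position of 28 (C11 is a bridgehead). The silyl group stays to the end so that the β-hydroxy ketone is never exposed to base.

**C16 itself.** Removing C16 from between C15 and C13 turns 28 into cyclobutanone 27. The forward step is a one-carbon ring expansion in which C13 must migrate. This cut is accepted because it reduces rings C and D to a four-membered ring that a single cycloaddition can make.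

**C15–C11 and C12–C13.** Both bonds of 27 are cut together, giving ketene 26 with an (E)-silyloxyvinyl arm on C9. The polarity matches: the ketene carbon C15 is electrophilic and C11, β to the enol ether oxygen, is nucleophilic. The forward [2+2] sets C11 and C13 by bridging and C12 from the alkene geometry. Ketene 26 comes from acid 24.

**C11–C12.** The enol ether of 24 is the silylated enol of aldehyde 22, and C12 is a one-carbon extension of a C11 aldehyde. That aldehyde is masked as lactol 16, which the ylide from 17 opens to the enol ether 18. The cut is placed here because it turns the lactone carbonyl that the tether leaves behind into the ring-C carbon C11 and frees the C1 oxygen in the same step.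

**Configuration at C1 and C6.** Diacetate 21 comes from diol 20, and 20 from dione 19, because both carbinol centres can be set by hydride from the β face: axial attack at C1 and equatorial attack at C6, where the α face is blocked by two axial methyl groups. Dione 19 comes from diol 18 by one oxidation, so the inversion at C1 and the correction at C6 share three steps.

**C6–O and C5–H.** The 6β-alcohol and the 5β-hydrogen of 15 come from the C5=C6 alkene of 13 by hydroboration on the β face. Lactol 16 comes from lactone 15 by partial reduction, which requires the C15 ester to be tert-butyl.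

**C9–C10 and C7–C8 (key cut).** Lactone 13 is opened across ring B to the alkynoate ester 12. No other cut makes the quaternary centre, the tetrasubstituted alkene and both carbon arms (C11 on C9, C14–C13–C15 on C8) at once. The forward Diels–Alder reaction must deliver C9 to the β face of C10, which the tether from the β-oxygen on C1 enforces.

**The ester and the alkyne.** Ester 12 is cut at C1–O into alcohol 8 and acid 11. Acid 11 comes from 10 by carboxylation of the terminal alkyne, and 10 from 9.

**The dienol.** Alcohol 8 comes from dienone 7 by enantioselective reduction, which sets the only stereocentre that is not substrate-controlled. The C5–C6 bond of 7 is cut to vinyl reagent 5 and vinylogous ester 4 (addition, then transposition). Compound 4 comes from 1 through 2 and 3 by two enolate methylations. This avoids an allylic oxidation of a vinyl diene.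

## Alternatives that were turned down

Alternative 1: The C11–C15 bond is cut and C15 is put back on C8, with the alkene at C9=C11; this gives the 17-nor ent-kaur-9(11)-en-15-one A1. In the forward step, direct irradiation of the β,γ-unsaturated ketone A1 cleaves C8–C15 and recombines the acyl–allyl pair at C11, which should give A2 with the alkene at C8=C9. In its favour, the configuration at C11, C12 and C13 is inherited suprafacially from A1, so no facial question arises in the bridged part; on this point it is stronger than the chosen route. Against it, A2 is itself a β,γ-unsaturated ketone that absorbs the same light, so a photostationary mixture, decarbonylation and the oxa-di-π-methane pathway all compete. A1 also needs two quaternary centres (C8 and C10) flanking C9, a 9(11)-alkene and the full oxygenation pattern before the key step, so the hard part is only moved. The chosen strategy needs one quaternary centre, makes the tetrasubstituted alkene thermally and has no photoequilibrium.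

Alternative 2: The C9–C11 bond is cut, giving enol triflate A3 with a cyclopentane-1,3-dione on the C14 arm. In the forward step a zerovalent palladium catalyst (for example from Pd2(dba)3 and a bulky phosphine, with K3PO4) should couple the triflate carbon C9 with the acidic dione carbon C11 and close ring C to the bridged dione A4. In its favour, the dione brings C11, C12, C13, C15 and C16 in one piece, so no ring expansion is needed; on convergence it is stronger than the chosen route. Against it, C9 is flanked by quaternary C10, the new C11 is a bridgehead between two carbonyls that cannot enolise, and such a dione is open to retro-Claisen cleavage under the basic coupling conditions. The two ketones of A4 must then be told apart, with C12 reduced from one face only, and the C13 stereocentre of A3 must be set beforehand because it decides the face of the bridge. A3 also still contains the C10 quaternary centre next to the alkene, for which this plan offers nothing. The chosen strategy solves exactly that part and avoids the bridged β-diketone.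

Alternative 3: The C15–C11 and C12–C13 bonds are cut together. In the forward step a ketene on the C8 arm adds in the crossed sense to an (E)-silyloxyvinyl arm on C9 and gives cyclobutanone A5. In its favour, it makes two bonds, two rings and three stereocentres in one polarity-matched step; for rings C and D it is as strong as anything available, and the chosen route uses the same cycloaddition later (A5 is compound 27, step 18). As the organising disconnection it was turned down. It presupposes the complete AB bicycle with two different arms on the tetrasubstituted alkene and says nothing about quaternary C10. It would also place the main strategic risk (face selection, the later ring expansion) at the very end, with no earlier step that justifies the investment. The chosen strategy puts the main risk early, on cheap material, and its key step delivers exactly the arm pattern that this cycloaddition needs.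

Key step: step 9

## Route

Step 1
Reactants: 1 2-methylcyclohexane-1,3-dione
Product: 2 3-isobutoxy-2-methylcyclohex-2-en-1-one
Conditions: i-BuOH, p-TsOH (cat.), toluene, reflux, Dean–Stark
Reagents that add atoms: 2-methylpropan-1-ol, CC(C)CO
Why: Acid-catalysed O-alkylation of the symmetric cyclic 1,3-dione (vinylogous ester formation), driven by azeotropic removal of water.

Step 2
Reactants: 2 3-isobutoxy-2-methylcyclohex-2-en-1-one
Product: 3 3-isobutoxy-2,6-dimethylcyclohex-2-en-1-one (racemic)
Conditions: LiN(i-Pr)2, THF, −78 °C; MeI, −78 → 0 °C
Reagents that add atoms: iodomethane, CI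
Why: Kinetic α'-deprotonation of the vinylogous ester and enolate alkylation (first stage of a Stork–Danheiser sequence); the new centre is removed again in step 3.

Step 3
Reactants: 3 3-isobutoxy-2,6-dimethylcyclohex-2-en-1-one
Product: 4 3-isobutoxy-2,6,6-trimethylcyclohex-2-en-1-one
Conditions: LiN(i-Pr)2, THF, −78 °C; MeI, DMPU, −78 → 25 °C
Reagents that add atoms: iodomethane, CI
Why: A second enolate methylation at the same α'-carbon builds the gem-dimethyl carbon that becomes C4.

Step 4
Reactants: 4 3-isobutoxy-2,6,6-trimethylcyclohex-2-en-1-one; 5 vinylmagnesium bromide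
Product: 7 2,4,4-trimethyl-3-vinylcyclohex-2-en-1-one, via carbinol adduct 6 (not isolated)
Conditions: CeCl3, THF, −78 → 0 °C; then 1 M HCl, 0 °C
Reagents that add atoms: water, O
Why: 1,2-Addition of the vinyl organocerium reagent to the hindered carbonyl, then acid-induced ionisation of the tertiary allylic alcohol and hydrolysis of the enol ether (Stork–Danheiser enone transposition) should give the 3-vinyl enone with the ketone at the future C1.

Step 5
Reactants: 7 2,4,4-trimethyl-3-vinylcyclohex-2-en-1-one
Product: 8 (1R)-2,4,4-trimethyl-3-vinylcyclohex-2-en-1-ol
Conditions: (S)-2-methyl-CBS-oxazaborolidine (10 mol%), catecholborane, toluene, −78 °C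
Reagents that add atoms: none
Why: Corey–Bakshi–Shibata reduction with the fully substituted alkene carbon as the large group and the ring CH2 as the small one; the (S)-catalyst should give the (R)-carbinol (β-oxygen at the future C1), and catecholborane at low temperature spares the diene.

Step 6
Reactants: 9 pent-4-ynoic acid
Product: 10 tert-butyl pent-4-ynoate
Conditions: isobutene, H2SO4 (cat.), CH2Cl2, sealed vessel, 25 °C
Reagents that add atoms: 2-methylpropene, CC(C)=C
Why: Acid-catalysed addition of the carboxylic acid to isobutene gives the tert-butyl ester without touching the alkyne.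

Step 7
Reactants: 10 tert-butyl pent-4-ynoate
Product: 11 6-tert-butoxy-6-oxohex-2-ynoic acid
Conditions: AgI (2 mol%), Cs2CO3, CO2 (1 atm), DMF, 50 °C; then cold aq. KHSO4
Reagents that add atoms: carbon dioxide, O=C=O
Why: Catalytic C–H carboxylation of the terminal alkyne through a silver acetylide; the carbonate base is too weak to enolise the ester, so only the alkyne end is carboxylated.

Step 8
Reactants: 8 (1R)-2,4,4-trimethyl-3-vinylcyclohex-2-en-1-ol; 11 6-tert-butoxy-6-oxohex-2-ynoic acid
Product: 12 tert-butyl (1R)-2,4,4-trimethyl-3-vinylcyclohex-2-en-1-yl hex-2-ynedioate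
Conditions: DCC, DMAP (cat.), CH2Cl2, −20 → 0 °C
Reagents that add atoms: none
Why: Steglich esterification; the low temperature suppresses conjugate addition of DMAP to the ynoate, and the carbinol centre is not involved.

Step 9
Reactants: 12 tert-butyl (1R)-2,4,4-trimethyl-3-vinylcyclohex-2-en-1-yl hex-2-ynedioate
Product: 13 tricyclic lactone (rings A and B with C5=C6 and C8=C9, γ-lactone C1(β-O)–O–C11(=O)–C9, 10α-methyl, 4,4-dimethyl, C8–CH2CH2CO2t-Bu)
Conditions: toluene (0.01 M), BHT, propylene oxide, 150 °C, sealed tube
Reagents that add atoms: none
Why: Heating populates the s-cis rotamer of the ester and the s-cis diene, and a concerted thermal [4+2] cycloaddition joins the electron-poor alkyne carbon C9 to C10 and C8 to C7. The closest known reaction type is the intramolecular Diels–Alder reaction of alkynoate esters of 3-vinylcyclohex-2-en-1-ols, which gives 1-oxygenated decalin lactones of the labdane type. Ring B is closed as the six-membered cycloadduct ring itself (a cyclohexa-1,4-diene), and the γ-lactone C1–O–C11–C9–C10 is closed as the five-membered ring spanned by the three-atom tether in a fused mode. The new stereocentre C10 is controlled by C1: the short tether reaches only the face of C10 on which the C1 oxygen stands, so C9 arrives β and the methyl group is left α. Regiochemistry is not open because the tether allows only the C9–C10/C8–C7 pairing. The step needs chemoselectivity for cycloaddition over loss of the alkynoic acid from the allylic ester; high dilution, an acid scavenger, a radical inhibitor and the activation of the alkyne by its own ester carbonyl should secure it. The product cannot aromatise because C10 is quaternary, and its two alkenes differ (C8=C9 conjugated and tetrasubstituted, C5=C6 isolated and trisubstituted), which step 10 uses.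

Step 10
Reactants: 13 tricyclic lactone
Product: 15 6β-hydroxy-5β-H lactone (C5=C6 of 13 replaced by H5β and 6β-OH), via C6 alkylborane 14 (not isolated)
Conditions: BH3·THF, THF, 0 → 25 °C; then NaOH, H2O2, 0 °C; pH 3 work-up
Reagents that add atoms: hydrogen peroxide, OO
Why: Hydroboration–oxidation; boron goes to the less substituted C6 and hydrogen to C5 by syn addition on the β face, opposite the two axial methyl groups on C10 and C4, while the conjugated tetrasubstituted alkene and both esters should stay untouched.

Step 11
Reactants: 15 6β-hydroxy-5β-H lactone
Product: 16 lactol (C11 hemiacetal of 15, mixture of anomers)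
Conditions: i-Bu2AlH (2.5 equiv), CH2Cl2, −78 °C; aq. potassium sodium tartrate
Reagents that add atoms: none
Why: Partial 1,2-reduction of the lactone to the lactol; the tert-butyl ester is much slower at −78 °C, and the lactol cannot dehydrate to a furan because C10 is quaternary.

Step 12
Reactants: 16 lactol; 17 (methoxymethyl)triphenylphosphonium chloride
Product: 18 1β,6β-diol with a 2-methoxyvinyl arm on C9 (E/Z mixture) and C8–CH2CH2CO2t-Bu
Conditions: KOt-Bu, THF, 0 → 45 °C
Reagents that add atoms: none
Why: Wittig reaction on the open hydroxy-aldehyde form of the lactol, a 2,6,6-trisubstituted cyclohexenecarbaldehyde of a type known to accept this ylide; it adds C12 and frees the C1 hydroxyl, and the enol ether geometry is irrelevant because it is hydrolysed in step 16.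

Step 13
Reactants: 18 1β,6β-diol
Product: 19 1,6-dione (5β-H)
Conditions: Dess–Martin periodinane, NaHCO3, CH2Cl2, 0 → 25 °C
Reagents that add atoms: none
Why: Buffered Dess–Martin oxidation of both secondary alcohols under non-enolising conditions, so that H5 and the enol ether should survive.

Step 14
Reactants: 19 1,6-dione
Product: 20 1α,6α-diol
Conditions: NaBH4, MeOH–THF, −20 °C
Reagents that add atoms: none
Why: Borohydride reduction under steric approach control: at C6 the α face is closed by the syn-axial methyl groups on C10 and C4, so hydride adds from β and leaves the axial 6α-alcohol; at C1 axial attack from the β face gives the equatorial 1α-alcohol, which inverts the centre that the tether had set.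

Step 15
Reactants: 20 1α,6α-diol
Product: 21 1α,6α-diacetate
Conditions: Ac2O, DMAP, pyridine, 50 °C
Reagents that add atoms: acetic anhydride, CC(=O)OC(C)=O
Why: DMAP-catalysed acylation; warming is needed for the axial 6α-alcohol between two axial methyl groups.

Step 16
Reactants: 21 1α,6α-diacetate
Product: 22 aldehyde acid (C9–CH2CHO, C8–CH2CH2CO2H, 1α,6α-diacetate)
Conditions: CF3CO2H–CH2Cl2 (1:4), H2O (5 equiv), 0 → 25 °C
Reagents that add atoms: water, O
Why: Acidolysis removes the tert-butyl ester and hydrolyses the enol ether in one operation while the acetates hold; any shift of C8=C9 into conjugation with the aldehyde is harmless, because step 17 converges on the same dienol ether.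

Step 17
Reactants: 22 aldehyde acid
Product: 24 (E)-silyl dienol ether acid (C9–CH=CH–OSi(i-Pr)3, C8–CH2CH2CO2H), via bis-silyl derivative 23 (not isolated)
Conditions: i-Pr3SiOTf, Et3N, CH2Cl2, −78 → 0 °C; then K2CO3, MeOH, 0 °C; pH 6 phosphate buffer
Reagents that add atoms: triisopropylsilyl trifluoromethanesulfonate, CC(C)[Si](OS(=O)(=O)C(F)(F)F)(C(C)C)C(C)C
Why: Soft enolisation and O-silylation of the aldehyde towards C11, its only α-carbon; the (E) isomer is expected because a (Z)-silyloxy group would clash with the fully substituted C9, and brief methanolysis cleaves the labile silyl ester but not the hindered acetates.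

Step 18
Reactants: 24 (E)-silyl dienol ether acid
Product: 27 cyclobutanone (bicyclo[3.1.1]heptenone fused at C8=C9; C15=O on the β face, C12–OSi(i-Pr)3 on the α face with the silyloxy group anti to C8=C9), via acid chloride 25 (not isolated), via ketene 26 (not isolated)
Conditions: 1-chloro-N,N,2-trimethylprop-1-en-1-amine, CH2Cl2, 0 °C; then slow addition to Et3N, toluene, 80 °C (0.005 M)
Reagents that add atoms: none
Why: Neutral formation of the acid chloride and dehydrochlorination give the monoalkylketene 26, which adds to the enol ether in an intramolecular ketene–alkene [2+2] cycloaddition of the crossed (bridged) type: the electrophilic ketene carbon C15 bonds to the nucleophilic C11, and C13 to the oxygen-bearing C12. C11 and C13 are set together by the bridging, C12 follows from the (E) geometry (suprafacial addition puts the silyloxy group anti to the C8=C9 bridge), and C12 is expected on the α face because the β side of C11 is occupied by C1 and its acetate.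

Step 19
Reactants: 27 cyclobutanone
Product: 28 cyclopentanone (bicyclo[3.2.1]octenone: C15=O on C11, C16H2 on C13, 12-OSi(i-Pr)3)
Conditions: CH2N2, Et2O–MeOH, 0 → 25 °C
Reagents that add atoms: diazomethane, C=[N+]=[N-]
Why: Diazomethane ring expansion of the strained cyclobutanone (Büchner–Curtius–Schlotterbeck type); C13, the less encumbered α-carbon with an sp3 neighbour, should migrate with retention in preference to the vinyl-substituted C11, and the cyclopentanone reacts much more slowly. No Lewis acid is used because 3-silyloxycyclobutanones ring-open under Lewis acids, and the step comes before methylenation because an enone would add diazomethane.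

Step 20
Reactants: 28 cyclopentanone
Product: 30 12-O-triisopropylsilyl ether of the target (C16=C17 in place), via Mannich base 29 (not isolated)
Conditions: (CH2O)n, N-methylanilinium trifluoroacetate, THF, 65 °C
Reagents that add atoms: formaldehyde (as paraformaldehyde), C=O
Why: Mannich-type α-methylenation with elimination of the amine; C16 is the only enolisable position because C11 is a bridgehead, and the weakly acidic medium spares the acetates and the silyl ether.

Step 21
Reactants: 30 12-O-triisopropylsilyl ether of the target
Product: 31 1alpha,6alpha-diacetoxyjungermannenone C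
Conditions: HF·pyridine, pyridine, THF, 0 → 25 °C
Reagents that add atoms: none
Why: Fluoride-mediated cleavage of the silyl ether under buffered, slightly acidic conditions; base is avoided because the β-hydroxy ketone could cleave by retro-aldol reaction and the enone could add nucleophiles.

## Compound list

1 | 2-methylcyclohexane-1,3-dione | CC1C(=O)CCCC1=O | starting material
2 | 3-isobutoxy-2-methylcyclohex-2-en-1-one | CC1=C(OCC(C)C)CCCC1=O | intermediate
3 | 3-isobutoxy-2,6-dimethylcyclohex-2-en-1-one (racemic) | CC1=C(OCC(C)C)CCC(C)C1=O | intermediate
4 | 3-isobutoxy-2,6,6-trimethylcyclohex-2-en-1-one | CC1=C(OCC(C)C)CCC(C)(C)C1=O | intermediate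
5 | vinylmagnesium bromide | C=C[Mg]Br | starting material
6 | 3-isobutoxy-2,6,6-trimethyl-1-vinylcyclohex-2-en-1-ol (racemic, not isolated) | C=CC1(O)C(C)=C(OCC(C)C)CCC1(C)C | intermediate
7 | 2,4,4-trimethyl-3-vinylcyclohex-2-en-1-one | C=CC1=C(C)C(=O)CCC1(C)C | intermediate
8 | (1R)-2,4,4-trimethyl-3-vinylcyclohex-2-en-1-ol | C=CC1=C(C)[C@H](O)CCC1(C)C | intermediate
9 | pent-4-ynoic acid | C#CCCC(=O)O | starting material
10 | tert-butyl pent-4-ynoate | C#CCCC(=O)OC(C)(C)C | intermediate
11 | 6-tert-butoxy-6-oxohex-2-ynoic acid | OC(=O)C#CCCC(=O)OC(C)(C)C | intermediate
12 | tert-butyl (1R)-2,4,4-trimethyl-3-vinylcyclohex-2-en-1-yl hex-2-ynedioate (Diels–Alder precursor) | C=CC1=C(C)[C@H](OC(=O)C#CCCC(=O)OC(C)(C)C)CCC1(C)C | intermediate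
13 | tricyclic lactone: C5=C6 and C8=C9, γ-lactone C1(β-O)–O–C11(=O)–C9, 10α-methyl, tert-butyl propanoate arm on C8 | O=C1O[C@@H]2CCC(C)(C)C3=CCC(CCC(=O)OC(C)(C)C)=C1[C@]23C | intermediate
14 | C6β alkylborane of 13 with H5β (not isolated) | O=C1O[C@@H]2CCC(C)(C)[C@H]3[C@H](B)CC(CCC(=O)OC(C)(C)C)=C1[C@]23C | intermediate
15 | 6β-hydroxy-5β-H lactone | O=C1O[C@@H]2CCC(C)(C)[C@H]3[C@H](O)CC(CCC(=O)OC(C)(C)C)=C1[C@]23C | intermediate
16 | lactol (C11 hemiacetal, anomeric mixture), 6β-ol | OC1O[C@@H]2CCC(C)(C)[C@H]3[C@H](O)CC(CCC(=O)OC(C)(C)C)=C1[C@]23C | intermediate
17 | (methoxymethyl)triphenylphosphonium chloride | COC[P+](c1ccccc1)(c1ccccc1)c1ccccc1.[Cl-] | starting material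
18 | 1β,6β-diol with 2-methoxyvinyl arm on C9 (E/Z) and tert-butyl propanoate arm on C8 | COC=CC1=C(CCC(=O)OC(C)(C)C)C[C@@H](O)[C@@H]2C(C)(C)CC[C@@H](O)[C@@]12C | intermediate
19 | 1,6-dione (5β-H, 10α-methyl) | COC=CC1=C(CCC(=O)OC(C)(C)C)CC(=O)[C@@H]2C(C)(C)CCC(=O)[C@@]12C | intermediate
20 | 1α,6α-diol | COC=CC1=C(CCC(=O)OC(C)(C)C)C[C@H](O)[C@@H]2C(C)(C)CC[C@H](O)[C@@]12C | intermediate
21 | 1α,6α-diacetate | COC=CC1=C(CCC(=O)OC(C)(C)C)C[C@H](OC(C)=O)[C@@H]2C(C)(C)CC[C@H](OC(C)=O)[C@@]12C | intermediate
22 | aldehyde acid: C9–CH2CHO, C8–CH2CH2CO2H, 1α,6α-diacetate | O=CCC1=C(CCC(=O)O)C[C@H](OC(C)=O)[C@@H]2C(C)(C)CC[C@H](OC(C)=O)[C@@]12C | intermediate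
23 | triisopropylsilyl ester of 24 (not isolated) | CC(C)[Si](O/C=C/C1=C(CCC(=O)O[Si](C(C)C)(C(C)C)C(C)C)C[C@H](OC(C)=O)[C@@H]2C(C)(C)CC[C@H](OC(C)=O)[C@@]12C)(C(C)C)C(C)C | intermediate
24 | (E)-silyl dienol ether acid: C9–CH=CH–OSi(i-Pr)3, C8–CH2CH2CO2H | CC(C)[Si](O/C=C/C1=C(CCC(=O)O)C[C@H](OC(C)=O)[C@@H]2C(C)(C)CC[C@H](OC(C)=O)[C@@]12C)(C(C)C)C(C)C | intermediate
25 | acid chloride of 24 (not isolated) | CC(C)[Si](O/C=C/C1=C(CCC(=O)Cl)C[C@H](OC(C)=O)[C@@H]2C(C)(C)CC[C@H](OC(C)=O)[C@@]12C)(C(C)C)C(C)C | intermediate
26 | ketene C14–C13H=C15=O on C8 (not isolated) | CC(C)[Si](O/C=C/C1=C(CC=C=O)C[C@H](OC(C)=O)[C@@H]2C(C)(C)CC[C@H](OC(C)=O)[C@@]12C)(C(C)C)C(C)C | intermediate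
27 | cyclobutanone: C15=O bridge β, C12–OSi(i-Pr)3 bridge α, silyloxy anti to C8=C9 | O=C1[C@@H]2C3=C(C[C@H](OC(C)=O)[C@@H]4C(C)(C)CC[C@H](OC(C)=O)[C@@]34C)C[C@H]1[C@@H]2O[Si](C(C)C)(C(C)C)C(C)C | intermediate
28 | cyclopentanone: 17-nor ketone, C15=O on C11, C16H2 on C13, 12-OSi(i-Pr)3 | C1C(=O)[C@@H]2C3=C(C[C@H](OC(C)=O)[C@@H]4C(C)(C)CC[C@H](OC(C)=O)[C@@]34C)C[C@H]1[C@@H]2O[Si](C(C)C)(C(C)C)C(C)C | intermediate
29 | Mannich base: 16-[(N-methylanilino)methyl] derivative of 28 (not isolated) | CN(CC1C(=O)[C@@H]2C3=C(C[C@H](OC(C)=O)[C@@H]4C(C)(C)CC[C@H](OC(C)=O)[C@@]34C)C[C@H]1[C@@H]2O[Si](C(C)C)(C(C)C)C(C)C)c1ccccc1 | intermediate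
30 | 12-O-triisopropylsilyl ether of the target | C=C1C(=O)[C@@H]2C3=C(C[C@H](OC(C)=O)[C@@H]4C(C)(C)CC[C@H](OC(C)=O)[C@@]34C)C[C@H]1[C@@H]2O[Si](C(C)C)(C(C)C)C(C)C | intermediate
31 | 1alpha,6alpha-diacetoxyjungermannenone C | C=C1C(=O)[C@@H]2C3=C(C[C@H](OC(C)=O)[C@@H]4C(C)(C)CC[C@H](OC(C)=O)[C@@]34C)C[C@H]1[C@@H]2O | target

## Step count and least certain steps

Total step count: 21. Longest linear sequence: 19 steps (steps 1–5 and 8–21); steps 6 and 7 form the side branch to acid 11.

**Step 9 (key step).** The most likely failure is thermal loss of the alkynoic acid from the allylic ester (ionisation or ester pyrolysis) outrunning cycloaddition, because the reactive s-cis ester rotamer is sparsely populated and the diene carries an inside methyl group at C10 that disfavours its s-cis form. The fallback replaces the tether by an intermolecular, hydroxyl-directed cycloaddition; it sets out from 8 and 11 and comes back at 13. Acid 11 would be methylated (MeI, K2CO3, DMF) to methyl tert-butyl hex-2-ynedioate F1. Alcohol 8 and F1 would then be combined neat or under high pressure, with a hydrogen bond from the allylic hydroxyl to the ynoate carbonyl steering the alkyne to the face of the oxygen and the usual ortho orientation joining the ester-bearing carbon to C10. The resulting hydroxy diester cycloadduct F2, whose C1 hydroxyl is cis to C9, should close to lactone 13 on warming with a trace of acid.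

**Step 17.** What may go wrong is loss of geometric control in the enolisation: α-deprotonation of the silylated aldehyde could give part of the (Z)-enol ether, which would invert C12 in step 18. The fallback changes how the geometry is set; it sets out from 22 and comes back at 24. Aldehyde 22 would first be equilibrated with DBU to the conjugated enal acid F3 (C9=C11, C8–H). Silylation of F3 under the same conditions then proceeds by γ-deprotonation at C8 of an enal that is held s-trans by its disubstituted β-carbon, and this conformation maps directly onto the (E)-enol ether of 24.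

**Step 18.** Three processes threaten the cycloaddition. The approach of the ketene to the two twist senses of the dienol ether may be poorly face-selective, since only C1 with its acetate and the C10 methyl tell the faces apart. The monoalkylketene may dimerise. The enol ether may be C-acylated without ring closure. The fallback uses a more electrophilic two-carbon partner; it sets out from 24 and comes back at 27. Acid 24 would be converted (isobutyl chloroformate, N-methylmorpholine, then pyrrolidine) into the pyrrolidine amide F4. Activation with Tf2O and 2,6-di-tert-butyl-4-methylpyridine would give a keteniminium ion that undergoes the same crossed [2+2] at lower temperature, forming the cyclobutaniminium triflate F5. Mild aqueous NaHCO3 hydrolysis of F5 gives 27. This answers the reactivity problems; if face selection is the problem, the remaining lever is the size of the group on the C1 oxygen.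

**Step 19.** The risk is migration of the wrong α-carbon (C11 instead of C13), because both are methine bridgeheads and differ only in their substituents. The fallback uses the wrong regioisomer instead of discarding it; it sets out from 27 and comes back at 30. If C11 migrates, the product is the isomeric ketone F5-homologue F6 (C16=O on C13, C15H2 on C11). Wittig methylenation of F6 with Ph3P=CH2 would give the 16-methylene compound F7. Allylic oxidation of F7 with SeO2 and t-BuOOH at C15, the only allylic CH2 of the exocyclic alkene, would give the 15-hydroxy-16-ene F8. Dess–Martin oxidation of F8 gives enone 30, so both regiochemical outcomes lead to the same compound. The open point in this fallback is competition from the allylic positions of the hindered C8=C9 alkene in the SeO2 step.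

## Further compounds

F1 | step 9 | methyl tert-butyl hex-2-ynedioate | COC(=O)C#CCCC(=O)OC(C)(C)C
F2 | step 9 | hydroxy diester cycloadduct: 1β-OH, C9–CO2Me, C5=C6 and C8=C9, 10α-methyl, tert-butyl propanoate arm on C8 | COC(=O)C1=C(CCC(=O)OC(C)(C)C)CC=C2C(C)(C)CC[C@@H](O)[C@@]12C
F3 | step 17 | conjugated enal acid: C9=C11H–C12HO, C8–H, C8–CH2CH2CO2H, 1α,6α-diacetate | O=CC=C1C(CCC(=O)O)C[C@H](OC(C)=O)[C@@H]2C(C)(C)CC[C@H](OC(C)=O)[C@@]12C
F4 | step 18 | pyrrolidine amide of 24 | CC(C)[Si](O/C=C/C1=C(CCC(=O)N2CCCC2)C[C@H](OC(C)=O)[C@@H]3C(C)(C)CC[C@H](OC(C)=O)[C@@]13C)(C(C)C)C(C)C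
F5 | step 18 | cyclobutaniminium triflate (pyrrolidinium ylidene at C15 of the skeleton of 27) | C1CC[N+](C1)=C5[C@@H]2C3=C(C[C@H](OC(C)=O)[C@@H]4C(C)(C)CC[C@H](OC(C)=O)[C@@]34C)C[C@H]5[C@@H]2O[Si](C(C)C)(C(C)C)C(C)C.[O-]S(=O)(=O)C(F)(F)F
F6 | step 19 | regioisomeric cyclopentanone: C16=O on C13, C15H2 on C11, 12-OSi(i-Pr)3 | O=C1C[C@@H]2C3=C(C[C@H](OC(C)=O)[C@@H]4C(C)(C)CC[C@H](OC(C)=O)[C@@]34C)C[C@H]1[C@@H]2O[Si](C(C)C)(C(C)C)C(C)C
F7 | step 19 | 16-methylene compound (15-deoxo analogue of 30) | C=C1C[C@@H]2C3=C(C[C@H](OC(C)=O)[C@@H]4C(C)(C)CC[C@H](OC(C)=O)[C@@]34C)C[C@H]1[C@@H]2O[Si](C(C)C)(C(C)C)C(C)C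
F8 | step 19 | 15-hydroxy-16-methylene compound (C15 epimers) | C=C1C(O)[C@@H]2C3=C(C[C@H](OC(C)=O)[C@@H]4C(C)(C)CC[C@H](OC(C)=O)[C@@]34C)C[C@H]1[C@@H]2O[Si](C(C)C)(C(C)C)C(C)C
A1 | alternative 1 | 17-nor ent-kaur-9(11)-en-15-one with 1α,6α-diacetoxy and 12-O-tert-butyldimethylsilyl groups (photolysis substrate) | C1C(=O)[C@@]23C[C@H](OC(C)=O)[C@@H]4C(C)(C)CC[C@H](OC(C)=O)[C@@]4(C)C2=C[C@@H](O[Si](C)(C)C(C)(C)C)[C@@H]1C3
A2 | alternative 1 | 12-O-tert-butyldimethylsilyl 17-nor target skeleton (product of the 1,3-acyl shift) | C1C(=O)[C@@H]2C3=C(C[C@H](OC(C)=O)[C@@H]4C(C)(C)CC[C@H](OC(C)=O)[C@@]34C)C[C@H]1[C@@H]2O[Si](C)(C)C(C)(C)C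
A3 | alternative 2 | C9 enol triflate with a cyclopentane-1,3-dione on the C14 arm, 1α,6α-diacetate | O=S(=O)(OC1=C(C[C@@H]2CC(=O)CC2=O)C[C@H](OC(C)=O)[C@@H]2C(C)(C)CC[C@H](OC(C)=O)[C@@]12C)C(F)(F)F
A4 | alternative 2 | AB-fused bicyclo[3.2.1]octene-12,15-dione | C1C(=O)[C@@H]2C3=C(C[C@H](OC(C)=O)[C@@H]4C(C)(C)CC[C@H](OC(C)=O)[C@@]34C)C[C@H]1C2=O
A5 | alternative 3 | AB-fused 12-triisopropylsilyloxybicyclo[3.1.1]heptenone (identical with 27) | O=C1[C@@H]2C3=C(C[C@H](OC(C)=O)[C@@H]4C(C)(C)CC[C@H](OC(C)=O)[C@@]34C)C[C@H]1[C@@H]2O[Si](C(C)C)(C(C)C)C(C)C
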